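Ring C is cut at O1–C2 and C4–C4a. Ring A then serves as an O,C-dinucleophile, 2-bromo-3,5-bis(allyloxy)phenol, whose phenoxide oxygen becomes O1 and whose C–Br carbon is the latent carbanion C4a. C2–C3–C4 is delivered as a strained, enantiopure 4-aryl-β-lactone that carries the finished ring B. In one flask the phenoxide opens the lactone at its benzylic carbon by SN2 (O1–C2, inversion, 4R to 2S), and bromine–lithium exchange then lets C4a capture the liberated carboxylate (C4–C4a). The step exploits the ortho relation of O1 and C4a on ring A and the 1,3-dielectrophilic C2/C4 pair held in the four-membered ring.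

Key step: step 8

Remark: Ar stands for 3-[(E)-3-hydroxy-3-methylbut-1-en-1-yl]-4-methoxy-5-(3-methylbut-2-en-1-yl)phenyl.
Remark: in step 5 the alkaloid pseudo-enantiomer must be the one that gives the 4R lactone; O-trimethylsilylquinine is assumed by analogy with the quinine-derived 4R lactone of the Nelson reaction with benzaldehyde, and O-trimethylsilylquinidine is used if the sense proves opposite.

Step 1
Reactants: 1 3-bromo-4-hydroxybenzaldehyde
Product: 2 3-bromo-4-hydroxy-5-iodobenzaldehyde
Conditions: NIS, TsOH·H2O (cat.), MeCN, rt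
Reagents that add atoms: N-iodosuccinimide, O=C1CCC(=O)N1I
Why: Electrophilic aromatic iodination, in which the phenol directs the iodine to its only free ortho position, which is also meta to the aldehyde.

Step 2
Reactants: 2 3-bromo-4-hydroxy-5-iodobenzaldehyde
Product: 3 3-bromo-5-iodo-4-methoxybenzaldehyde
Conditions: MeI, K2CO3, DMF, rt
Reagents that add atoms: iodomethane, CI
Why: Williamson O-methylation of an acidic phenoxide flanked by two halogens.

Step 3
Reactants: 3 3-bromo-5-iodo-4-methoxybenzaldehyde; 4 tributyl(3-methylbut-2-en-1-yl)stannane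
Product: 5 3-bromo-4-methoxy-5-(3-methylbut-2-en-1-yl)benzaldehyde
Conditions: Pd(PPh3)4 (5 mol%), DMF, 80 °C
Reagents that add atoms: none
Why: Stille coupling, in which oxidative addition into the carbon–iodine bond is much faster than into the carbon–bromine bond and reductive elimination at the less substituted allyl terminus should give the linear prenyl arene.

Step 4
Reactants: 5 3-bromo-4-methoxy-5-(3-methylbut-2-en-1-yl)benzaldehyde; 6 2-methylbut-3-en-2-ol
Product: 7 3-[(E)-3-hydroxy-3-methylbut-1-en-1-yl]-4-methoxy-5-(3-methylbut-2-en-1-yl)benzaldehyde (Ar–CHO)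
Conditions: Pd(OAc)2 (5 mol%), P(o-tol)3, Et3N, DMF, 100 °C
Reagents that add atoms: none
Why: Mizoroki–Heck reaction, in which the aryl group adds to the terminal carbon and the quaternary carbinol carbon offers no β-hydrogen, so syn-β-hydride elimination can only give the E styrene.

Step 5
Reactants: 7 Ar–CHO; 8 acetyl chloride
Product: 9 (R)-4-Ar-oxetan-2-one
Conditions: i-Pr2NEt, O-trimethylsilylquinine (10 mol%), LiClO4, CH2Cl2/Et2O, −78 °C
Reagents that add atoms: none
Why: Wynberg-type ketene–aldehyde [2+2] cycloaddition in Nelson's acyl halide–aldehyde cyclocondensation format, in which ketene made in situ from 8 is bound by the alkaloid as an ammonium enolate, adds to the Re face of the lithium-activated aldehyde and the aldolate closes to the lactone, so that C4 is set as R under catalyst control while the hindered tertiary alcohol should stay unacylated at −78 °C.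

Step 6
Reactants: 10 phloroglucinol
Product: 11 3,5-bis(allyloxy)phenol
Conditions: allyl bromide (2.0 equiv), K2CO3, DMF, rt
Reagents that add atoms: allyl bromide, C=CCBr
Why: Williamson etherification run to the diether stage, a statistical alkylation from which the diether is separated from mono- and triether.

Step 7
Reactants: 11 3,5-bis(allyloxy)phenol
Product: 12 2-bromo-3,5-bis(allyloxy)phenol
Conditions: NBS (1.0 equiv), CH2Cl2, −78 °C
Reagents that add atoms: N-bromosuccinimide, O=C1CCC(=O)N1Br
Why: Electrophilic aromatic bromination ortho to the free hydroxyl, whose two ortho positions are equivalent by symmetry and less shielded than the position between the two allyloxy groups, on a ring far more reactive than the allyl double bonds.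

Step 8
Reactants: 12 2-bromo-3,5-bis(allyloxy)phenol; 9 (R)-4-Ar-oxetan-2-one
Product: 16 (S)-5,7-bis(allyloxy)-2-Ar-chroman-4-one, via sodium carboxylate 13 (not isolated), via aryllithium 14 (not isolated), via gem-diolate 15 (not isolated)
Conditions: 12 (1.3 equiv), NaH, 15-crown-5, THF, 0 °C; 9 added slowly, rt; n-BuLi (2.4 equiv), −78 to −40 °C; AcOH, −78 °C
Reagents that add atoms: none
Why: Proposed new method: the crown-separated, weakly basic phenoxide of 12 attacks the benzylic C4 of lactone 9 by SN2 with alkyl–oxygen cleavage (closest known reactions: phenoxide and azide openings of β-lactones at the alkyl carbon), forming O1–C2 with inversion and giving carboxylate 13, while attack at the acyl carbon is reversible because the aryl ester alkoxide recloses to the lactone. n-BuLi then deprotonates the tertiary alcohol and exchanges bromine for lithium, and aryllithium 14 adds to its own carboxylate (Parham cyclisation, the closest known reaction type for this bond; 6-exo-trig) to form C4–C4a as gem-diolate 15. The ketone appears only on the acetic acid quench at −78 °C, so the flavanone never meets base and cannot racemise through retro-oxa-Michael opening. C2 is the only new stereocentre and is fixed by the lactone alone: stereospecific inversion turns 4R into 2S. The step needs O- over C-alkylation and alkyl- over acyl-oxygen cleavage (secured by the free, soft phenoxide, the strained benzylic C–O bond and slow addition of 9 to excess phenoxide, which also suppresses carboxylate-initiated oligomerisation), and it needs acylation to outrun 5-exo carbolithiation of the neighbouring allyl ether (secured by working without a diamine at or below −40 °C).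

Step 9
Reactants: 16 (S)-5,7-bis(allyloxy)-2-Ar-chroman-4-one
Product: 17 (S)-5,7-dihydroxy-2-Ar-chroman-4-one (target)
Conditions: Pd(PPh3)4 (5 mol%), N-methylaniline, THF, rt
Reagents that add atoms: none
Why: Tsuji–Trost deallylation, in which Pd(PPh3)4 ionises both aryl allyl ethers and the weakly basic N-methylaniline traps the allyl groups, so that neither acid (tertiary allylic alcohol) nor base (retro-oxa-Michael racemisation at C2) is present.

Compound list
1 | 3-bromo-4-hydroxybenzaldehyde | O=Cc1ccc(O)c(Br)c1 | starting material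
2 | 3-bromo-4-hydroxy-5-iodobenzaldehyde | O=Cc1cc(Br)c(O)c(I)c1 | intermediate
3 | 3-bromo-5-iodo-4-methoxybenzaldehyde | COc1c(Br)cc(C=O)cc1I | intermediate
4 | tributyl(3-methylbut-2-en-1-yl)stannane | CCCC[Sn](CCCC)(CCCC)CC=C(C)C | starting material
5 | 3-bromo-4-methoxy-5-(3-methylbut-2-en-1-yl)benzaldehyde | COc1c(Br)cc(C=O)cc1CC=C(C)C | intermediate
6 | 2-methylbut-3-en-2-ol | C=CC(C)(C)O | starting material
7 | 3-[(E)-3-hydroxy-3-methylbut-1-en-1-yl]-4-methoxy-5-(3-methylbut-2-en-1-yl)benzaldehyde | COc1c(/C=C/C(C)(C)O)cc(C=O)cc1CC=C(C)C | intermediate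
8 | acetyl chloride | CC(Cl)=O | starting material
9 | (R)-4-Ar-oxetan-2-one | O=C1C[C@H](c2cc(CC=C(C)C)c(OC)c(/C=C/C(C)(C)O)c2)O1 | intermediate
10 | phloroglucinol | Oc1cc(O)cc(O)c1 | starting material
11 | 3,5-bis(allyloxy)phenol | Oc1cc(OCC=C)cc(OCC=C)c1 | intermediate
12 | 2-bromo-3,5-bis(allyloxy)phenol | Oc1cc(OCC=C)cc(OCC=C)c1Br | intermediate
13 | sodium (S)-3-Ar-3-[2-bromo-3,5-bis(allyloxy)phenoxy]propanoate | [Na+].[O-]C(=O)C[C@@H](c1cc(CC=C(C)C)c(OC)c(/C=C/C(C)(C)O)c1)Oc1cc(OCC=C)cc(OCC=C)c1Br | intermediate (not isolated)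
14 | aryllithium from 13 (C4a–Li, carboxylate and tertiary alkoxide as Na/Li salts) | [Na+].[Li+].[O-]C(=O)C[C@@H](c1cc(CC=C(C)C)c(OC)c(/C=C/C(C)(C)[O-])c1)Oc1cc(OCC=C)cc(OCC=C)c1[Li] | intermediate (not isolated)
15 | gem-diolate of 16 (C4 bearing two O–, tertiary alkoxide, Na/Li salts) | [Na+].[Li+].[Li+].[O-]C1([O-])C[C@@H](c2cc(CC=C(C)C)c(OC)c(/C=C/C(C)(C)[O-])c2)Oc2cc(OCC=C)cc(OCC=C)c12 | intermediate (not isolated)
16 | (S)-5,7-bis(allyloxy)-2-Ar-chroman-4-one | O=C1C[C@@H](c2cc(CC=C(C)C)c(OC)c(/C=C/C(C)(C)O)c2)Oc2cc(OCC=C)cc(OCC=C)c12 | intermediate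
17 | (S)-5,7-dihydroxy-2-{3-[(E)-3-hydroxy-3-methylbut-1-en-1-yl]-4-methoxy-5-(3-methylbut-2-en-1-yl)phenyl}chroman-4-one | COc1c(/C=C/C(C)(C)O)cc([C@@H]2CC(=O)c3c(O)cc(O)cc3O2)cc1CC=C(C)C | target

Total step count: 9. Longest linear sequence: 7 steps (steps 1 to 5, 8 and 9).

Steps most likely to fail

Step 8 (bears the label). In the first stage the phenoxide may attack the acyl carbon and the adduct may eliminate to the cinnamate, the product carboxylate may oligomerise 9, or the benzylic C–O bond may ionise with loss of enantiopurity. In the second stage the aryllithium may carbolithiate the neighbouring allyl ether, abstract the C2 proton, or fail to acylate the carboxylate. The fallback uses known chemistry, sets out from 9 and 12 and returns at 16; it makes the two bonds in separate operations. Lactone 9 is opened at the acyl carbon with the chloromagnesium amide of N,O-dimethylhydroxylamine (MeONHMe·HCl, i-PrMgCl, THF, −20 °C) to give (R)-3-hydroxy-N-methoxy-N-methyl-3-Ar-propanamide F1. Phenol 12 is converted with n-BuLi (2 equiv, THF, −78 °C) into lithium 2-lithio-3,5-bis(allyloxy)phenoxide F2, which is added in excess to F1 and should give (R)-3-hydroxy-1-[2-hydroxy-4,6-bis(allyloxy)phenyl]-3-Ar-propan-1-one F3. Intramolecular Mitsunobu etherification (PPh3, DIAD, THF, 0 °C) then closes O1–C2 with inversion and gives 16.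

Step 5. The electron-rich aldehyde may react sluggishly, the tertiary alcohol may be acylated, the sense of induction may be opposite to that assumed, or the electron-rich lactone may decarboxylate or ionise on isolation. The fallback sets out from 7 and returns at 9. In a Braun acetate aldol, the dianion of (R)-2-hydroxy-1,2,2-triphenylethyl acetate (LDA, then MgBr2, THF, −100 °C, used in excess because of the free hydroxyl) adds to 7 and should give (R)-2-hydroxy-1,2,2-triphenylethyl (R)-3-hydroxy-3-Ar-propanoate F4. KOH in aqueous methanol then gives (R)-3-hydroxy-3-Ar-propanoic acid F5. PhSO2Cl in pyridine at 0 °C lactonises F5 through the mixed anhydride with retention and gives 9.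

Step 7. Bromination may be poorly position-selective (attack para to the hydroxyl, between the two allyloxy groups) or may go on to polybromination. The fallback sets out from 11 and returns at 12. Carbamoylation (ClCONEt2, NaH, THF) gives 3,5-bis(allyloxy)phenyl N,N-diethylcarbamate F6. Directed ortho-lithiation (s-BuLi, TMEDA, THF, −78 °C) at the position flanked by carbamate and allyloxy gives 2-lithio-3,5-bis(allyloxy)phenyl N,N-diethylcarbamate F7. Quenching at −78 °C with BrCCl2CCl2Br gives 2-bromo-3,5-bis(allyloxy)phenyl N,N-diethylcarbamate F8. NaOH in ethanol at reflux cleaves the carbamate and gives 12.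

Further compounds
F1 | step 8 | (R)-3-hydroxy-N-methoxy-N-methyl-3-Ar-propanamide | CON(C)C(=O)C[C@@H](O)c1cc(CC=C(C)C)c(OC)c(/C=C/C(C)(C)O)c1
F2 | step 8 | lithium 2-lithio-3,5-bis(allyloxy)phenoxide | [Li]Oc1cc(OCC=C)cc(OCC=C)c1[Li]
F3 | step 8 | (R)-3-hydroxy-1-[2-hydroxy-4,6-bis(allyloxy)phenyl]-3-Ar-propan-1-one | O=C(C[C@@H](O)c1cc(CC=C(C)C)c(OC)c(/C=C/C(C)(C)O)c1)c1c(O)cc(OCC=C)cc1OCC=C
F4 | step 5 | (R)-2-hydroxy-1,2,2-triphenylethyl (R)-3-hydroxy-3-Ar-propanoate | O=C(C[C@@H](O)c1cc(CC=C(C)C)c(OC)c(/C=C/C(C)(C)O)c1)O[C@H](c1ccccc1)C(O)(c1ccccc1)c1ccccc1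
F5 | step 5 | (R)-3-hydroxy-3-Ar-propanoic acid | OC(=O)C[C@@H](O)c1cc(CC=C(C)C)c(OC)c(/C=C/C(C)(C)O)c1
F6 | step 7 | 3,5-bis(allyloxy)phenyl N,N-diethylcarbamate | CCN(CC)C(=O)Oc1cc(OCC=C)cc(OCC=C)c1
F7 | step 7 | 2-lithio-3,5-bis(allyloxy)phenyl N,N-diethylcarbamate | CCN(CC)C(=O)Oc1cc(OCC=C)cc(OCC=C)c1[Li]
F8 | step 7 | 2-bromo-3,5-bis(allyloxy)phenyl N,N-diethylcarbamate | CCN(CC)C(=O)Oc1cc(OCC=C)cc(OCC=C)c1Br
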